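20.0 % of the starting material is what I write off first in this flask: this is the toll, the charge of protic impurity over the charge of starting material. It assumes that each protic impurity takes one starting material and gives no target, which makes the impurity the limiting reagent of that loss.

| flask | starting material | reagent in the second phase | protic impurity | remark | time | volume of the second phase over the first |
|---|---|---|---|---|---|---|
| amber | 0.20 M | 0.75 equiv | 0.040 M | run made earlier |  |  |
| blue | 0.20 M | 1.1 equiv | 0.040 M | run made earlier |  |  |
| flask | 0.20 M | 1.50 equiv | 0.0400 M |  | 8.0 min | 1.0 |

- amber (time / min: target / %, starting material / %): 0.417: 2, 84; 0.667: 0, 81; 0.833: 5, 79; 1.33: 8, 74; 2.00: 11, 69; 3.00: 15, 65; 5.00: 22, 53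
- blue (time / min: target / %, starting material / %): 0.417: 1, 86; 0.667: 1, 78; 0.833: 6, 75; 1.33: 8, 70; 2.00: 18, 65; 3.00: 21, 59; 5.00: 31, 49

(each reading ± 1.5 percentage points)

* target at 8.0 min, in percent of the starting material charged
* the change that raises the amount of target at 8.0 min, in percent of the starting material charged most ("none" if none brings more than 2 percentage points) (elm / alder / none)
* amount of target at 8.0 min, in percent of the starting material charged, after alder

- elm: doubling the transfer coefficient of the reagent in the second phase, all else as stated
- alder: doubling the amount of reagent in the second phase, all else as stated

- in the second phase: reagent in the second phase; everything else is in the first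
- charges count per volume of the first phase; a concentration in a rate is the amount of a species over the volume of its own phase; every rate counts per litre of the first phase
- the earlier runs hold the two phases in the same ratio of volumes as the flask asked about

I read the ladder from its first rung. At 0.667 min, target plus starting material reads 81.0 % in amber and 79.0 % in blue, close to the 80.0 % that the toll leaves, while target reads 0 % and 1 %. So from here on I reckon from that pool.

On the next rung, starting material in blue goes from that pool to 49 % at 5.00 min, a half-life of 7.07 min as a reading, far longer than the first rung. Amber, with less reagent, reads 8.42 min. Carrying blue's half-life to 8.0 min turns the pool into 43.5 % of target. That is my own estimate at blue's pace, and I expect this flask to stand somewhat above it, since this flask has more reagent than blue.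

The forecast gives 51 %, chooses alder and expects 70 % after it, holding of the other change that “Doubling transfer helps little if the chemistry is kinetically limited”. Its 51 % stands above my estimate.

    reagent in the reaction phase + target → over-reacted product (k = 0.00190 /M/s)
    starting material + protic impurity → quenched substrate (k = 0.240 /M/s)
    reagent in the reaction phase ⇌ reagent in the second phase, rate k3*([reagent in the reaction phase] - [reagent in the second phase]/K3) per volume of the first phase (partition coefficient = 0.490, kL = 0.0290 /s)
    starting material + reagent in the reaction phase → target (k = 0.0140 /M/s)

The flask gives 47.4 % of target; alder adds 11 percentage points against 0.31 points for elm and reaches 58.5 %, where the forecast said 70 %. At 0.168 min, the protic impurity has a half-life of 0.26 min, far shorter than the 7.1 min of starting material by the making of target, and at 8.00 min quenched substrate stands at 20.0 %, the toll of 20.0 %. With 0.050 M of starting material the toll is 80.0 %, and at 8.00 min that flask holds 70.7 % of quenched substrate, 12 % of its protic impurity and 11.1 % of target.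

All runs are calculated with made-up constants; the scatter is artificial.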